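The readings come from a simulation for substances that don't exist.

You charge 0.30 M of solid substrate against 0.750 M of reagent, 2.50 equivalents, so the solid substrate is the limiting reagent. Theta's last reading of 99 % suggests that the substrate ends as target, so what matters is how fast it gets there.

the same everywhere: solid substrate 0.30 M
- gamma: reagent 0.38 M; run made earlier
- theta: reagent 1.5 M; run made earlier
- flask: reagent 0.750 M; time 4.0 h

| run | time / h | target / % |
|---|---|---|
| gamma | 0.500 | 7 |
| gamma | 1.00 | 20 |
| gamma | 1.50 | 23 |
| gamma | 2.50 | 37 |
| gamma | 3.00 | 47 |
| gamma | 4.00 | 58 |
| theta | 0.333 | 18 |
| theta | 0.500 | 29 |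
| theta | 0.667 | 33 |
| theta | 1.00 | 55 |
| theta | 1.50 | 75 |
| theta | 2.50 | 91 |
| theta | 4.00 | 99 |

(readings scatter by 2 percentage points)
- as a solid, counted per litre of solution: solid substrate
- the numbers in the tables scatter with a standard deviation of 2 percentage points
- candidate steps: solid substrate <-> dissolved substrate; dissolved substrate + reagent -> target; reagent -> side product; reagent -> decomposition product
- at the start none of the solid substrate is in solution
- the target standing at 4.0 h, as a percentage of the solid substrate charged
- the change that raises the amount of target at 4.0 h, in percent of the solid substrate charged most ("none" if none brings more than 2 percentage points) (Saturday's / Monday's / Wednesday's / none)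
- amount of target at 4.0 h, in percent of the solid substrate charged, after Monday's
- Saturday's: doubling the dissolution coefficient of the solid substrate, all else as stated
- Monday's: doubling the solubility of the solid substrate, all else as stated
- Wednesday's: doubling the amount of reagent, all else as stated

I reckon in two phases. Once the solid has gone, the dissolved substrate decays, and theta's tail shows this: the untransformed part falls at 1.02 h⁻¹. Dividing by the reagent then present gives the tail constant 0.817 M⁻¹ h⁻¹, the fraction of dissolved substrate converted per hour per molar of reagent.

While solid stands, target grows steadily. Gamma gives 0.148 h⁻¹ per molar of reagent, in molar per hour, so [dissolved substrate] holds near 0.182 M. In the flask the solid therefore lasts about 1.15 h. The tail at the charged reagent gives 89.4 %.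

The weak link is that reagent, which the reaction consumes. Its tail mean is nearer 0.557 M, which gives 83.4 %. After Monday's, with everything taken as dissolved, I get 87.0 %. Wednesday's doubled reagent is theta itself, a gain of 16 percentage points. I take the gain from Saturday's doubled dissolution coefficient as small, an assumption that I have not reckoned.

The forecast says 84 %, Wednesday's and 87 %, on the ground that “Doubling reagent matches theta”.

The flask gives 82.5 %, with Wednesday's best at 15 points, and 84.7 % after Monday's.

    solid substrate ⇌ dissolved substrate, rate k1*(cs1 - [dissolved substrate]) while solid is left; crystals form when [dissolved substrate] > cs1 (solubility = 0.200 M, k = 0.00160 s⁻¹)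
    dissolved substrate + reagent → target (k = 2.50 × 10⁻⁴ M⁻¹ s⁻¹)
    reagent → side product (k = 8.80 × 10⁻⁶ s⁻¹)
    reagent → decomposition product (k = 2.70 × 10⁻⁷ s⁻¹)

Between 2.00 h and 4.00 h the flask's dissolved substrate falls from 41.1 % to 17.5 %, a rate of 0.427 h⁻¹. The tail constant times the mean simulated reagent gives 0.393 h⁻¹. With 1.3 M of reagent, my reckoning puts the end of the solid in the neighbouring flask at about 0.642 h, and its tail reagent near 1.09 M. The same reckoning gives 97.0 %. That flask stores 96.4 % of target, with 3.65 % still dissolved.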